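Early in both runs the target is already high, 68% after 10.0 s in the east run and 71% after 1.33 min in the north run, and each later reading lies lower.

the same everywhere: gas 2.2 mM (held)
- north: substrate 0.034 M; first nucleophile 0.060 M; temperature 5 °C; run made earlier
- east: substrate 0.075 M; first nucleophile 0.060 M; temperature 25 °C; run made earlier
- Wednesday's: substrate 0.050 M; first nucleophile 0.0600 M; temperature 25 °C; time 2.5 min
- Thursday's: substrate 0.050 M; first nucleophile 0.0600 M; temperature 10 °C; time 2.5 min
- Friday's: substrate 0.050 M; first nucleophile 0.0600 M; temperature 40 °C; time 2.5 min

- north (time / min: target / %): 1.33: 71; 2.50: 69; 4.00: 58; 5.00: 56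
- east (time / s: target / %): 10.0: 68; 20.0: 59; 50.0: 41; 120: 16

(standard deviation of a reading: 2 percentage points)

* the flask that comes out highest in amount of target, in percent of the substrate charged, or "all alike" when all lie within 1.5 percentage points (Wednesday's / Thursday's / Friday's / all alike)
* target at the end, in percent of the substrate charged, Wednesday's
* target at the end, in percent of the substrate charged, Thursday's
* target at the end, in percent of the substrate charged, Friday's

I read this as first-order decay of the target. The first and last east readings give a half-life of 52.7 s at 25 °C. Wednesday's 2.5 min therefore holds 2.85 half-lives. This half-life count, the flask's time over the target's half-life at the flask's temperature, is the number I carry. The target left is a ceiling divided by two for each half-life counted.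

The north readings give 10.7 min at 5 °C, so the activation energy reads 86.3 kJ/mol. That makes the half-life 5.55 min on Thursday's and 9.95 s on Friday's, and the counts 0.451 and 15.1.

Is one number enough? One east reading I have not used is a test: the half-life predicts 40.2% at 50.0 s, and 41% was read. Run back to zero time, the east run gives a ceiling of 77.6% and the north run 77.4%, despite different temperatures and charges. So I expect 10.8%, 56.8% and 0.00225% on Wednesday's, Thursday's and Friday's, with Thursday's highest, since its count is lower than the others.

The forecast names Thursday's, with 11%, 57% and 0.3%, the last higher than mine, and its ground is “a fast-step ceiling near 78% seems likely”.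

The flasks give 10.7%, 56.7% and 0.0433%, and Thursday's is highest; Friday's lies above my count's figure. Other capture product ends at 15.0%, 16.2% and 13.6% in Wednesday's, Thursday's and Friday's, a spread of 2.6 percentage points, while the count runs from 0.451 to 15.1. Wednesday's holds 30.6% at 1.25 min. The 1.42 half-lives still to come leave 11.4%, and the flask holds 10.7%.

    target → over-reaction product (k = 0.0140 /s, Ea = 75.0 kJ/mol)
    gas ⇌ second nucleophile, rate k2*(csat - [second nucleophile]) (kL = 29.0 /s)
    substrate ⇌ intermediate (K = 0.290, k = 0.380 /s, Ea = 81.0 kJ/mol, ΔH = −27.0 kJ/mol)
    second nucleophile + intermediate → other capture product (k = 1300 /M/s, Ea = 38.0 kJ/mol)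
    first nucleophile + intermediate → target (k = 450 /M/s, Ea = 42.0 kJ/mol)
    substrate ⇌ dormant form (K = 6.50, k = 0.00320 /s, Ea = 88.0 kJ/mol, ΔH = −10.0 kJ/mol)
    (constants at 25 °C)

Read Friday's flask at 40 s instead. The count is 4.02, so I expect 4.78%. It holds 8.22%.

The numbers in the tables come from a simulation with constants of no real substance, and the scatter is random.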